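The constants are those of an exercise; the rest is arithmetic.

At early times the precatalyst releases free catalyst, with a half-life of 0.43 d. Each free catalyst then stands at a fork: it turns substrate into product and comes back, or it meets another free catalyst and both become spent catalyst. We have to choose the next run: wait longer, or charge more precatalyst.

    2 free catalyst → spent catalyst (k1 = 413 L mol⁻¹ h⁻¹)
    substrate + free catalyst → free catalyst + product (k2 = 341 L mol⁻¹ h⁻¹)
    precatalyst → free catalyst (k3 = 0.0667 h⁻¹)

- south: substrate 0.050 M; precatalyst 0.12 mM; time 2.5 d
- south-east: substrate 0.050 M; precatalyst 0.12 mM; time 5.0 d

1. which of these there is most of at the end, counted by the substrate in it, south (product / substrate)
2. which of these there is most of at the end, counted by the substrate in it, south-east (product / substrate)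
3. the largest of these amounts at the end, in percent of the substrate charged, south
4. the largest of these amounts at the end, in percent of the substrate charged, south-east

The substrate falls at a fractional rate of the turnover constant times c(free catalyst). The inverse of c(free catalyst) rises steadily, at twice the loss constant, once release has ended. Dividing one by the other removes time, so c(substrate) follows c(free catalyst) raised to a power: the fork ratio 0.413, the turnover constant over twice the loss constant, a selectivity factor between turnover and loss.

Now we pretend that the whole charge is released at once. The substrate left is then the bracket (one plus twice the loss constant times charge times time) raised to minus the fork ratio. That gives 55.1% product in south and 65.2% in south-east. The reckoning is crude, since the first half-life of the free catalyst at full charge, 0.420 d, is close to the release half-life.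

Time and charge stand in the bracket as a product, so in this reckoning doubling either one does the same. Waiting needs no further charge of precatalyst, so we run south-east first.

The forecast gives product at 56.8% in south and product at 70.3% in south-east, both above our figures, on these grounds: “The Riccati equation linearises instead”.

The flasks give product at 56.9% in south and product at 70.3% in south-east.

At the end of south-east, c(free catalyst) stands at 10.3% of the catalyst charged, so its half-life by its own loss is 4.09 d, shorter than the 6.9 d of the substrate by turnover. The ratio of these two half-lives is, by their definitions, the natural logarithm of two over the fork ratio, 1.68. For the neighbour of south-east charged with 3.0 × 10⁻⁴ M of precatalyst, the bracket gives 75.7% product, and that flask reads 84.5%.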